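| setting | eta | beta | north-west | east |
|---|---|---|---|---|
| substrate | 0.10 M | 0.10 M | 0.10 M | 0.10 M |
| partner | 0.17 M (fed, over 1.5 h) | 0.26 M (fed, over 1.5 h) | 0.120 M | 0.120 M (fed, over 1.5 h) |
| temperature | 0 °C | 11 °C | 5 °C | 5 °C |
| remark | run made earlier; the fed solution adds 0.10 times the starting volume | run made earlier; the fed solution adds 0.10 times the starting volume | everything together at the start, the whole solution of partner included, so that from the start the volume is larger by 0.10 times the starting volume | the fed solution adds 0.10 times the starting volume |
| time |  |  | 0.50 h | 1.5 h |

| run | time / min | target / % | isomer of the product / % | substrate / % |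
|---|---|---|---|---|
| eta | 25.0 | 7 | 0 | 85 |
| eta | 50.0 | 18 | 0 | 75 |
| eta | 60.0 | 23 | 0 | 68 |
| eta | 90.0 | 36 | 1 | 59 |
| beta | 25.0 | 30 | 3 | 53 |
| beta | 50.0 | 59 | 10 | 29 |
| beta | 60.0 | 61 | 15 | 22 |
| beta | 90.0 | 59 | 25 | 11 |

(each reading ± 1.5 percentage points)

* which one finishes higher in share of target in all that became target or isomer of the product ("neither" within 2 percentage points) (north-west / east / neither)
* share of target in all that became target or isomer of the product, north-west
* share of target in all that became target or isomer of the product, east

- charges are per starting volume, the dose included; the dosed solution carries all of it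

The amounts in beta point to where the isomer of the product comes from: between 60.0 min and 90.0 min target stands at 61 % and then 59 %, while the isomer climbs from 15 % to 25 %. I therefore take the isomer as made from target at first order, with constant k. While target rises in a straight line from nothing, its mean age is half the elapsed time t, so the curve can be replaced by its mean:

N = k × t / 2, [isomer]/[target] ≈ N, share of target ≈ 1 / (1 + N)

N, the ageing number, is the turnover of an average target molecule. It folds rate and time into one figure.

Beta at 50.0 min gives k = 0.00678 /min at 11 °C. The isomer reading in eta is within its scatter of nothing, so I borrow the temperature factor from substrate loss, ln(substrate left) in beta over that in eta at 50.0 min, which is 4.30. Beta and eta differ in partner as well as in temperature, so it is my assumption that this factor belongs to the temperature and that the isomer step shares it. At 5 °C this gives k = 0.00306 /min.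

North-west: N = 0.0459, share 95.6 %.
East: N = 0.138, share 87.9 %.

The test is beta itself. At 25.0 min N is 0.0847 against a ratio read of 0.100, but at 90.0 min, with target flat, N is 0.305 against 0.424. While target still climbs, N stands within the scatter of the readings; once target is flat, it reads high on share.

The forecast says north-west, with 97 % (95 % to 98.5 %) and 91 % (87 % to 95 %): “What decides the share is how long the target sits.” My shares stand below its values, in the same order.

The flasks give north-west, with 94.6 % for north-west and 85.8 % for east.

    substrate → intermediate (k = 0.0118 /min, Ea = 84.0 kJ/mol)
    partner + intermediate → target (k = 1.92 /M/min, Ea = 64.0 kJ/mol)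
    target ⇌ isomer of the product (K = 1.63, k = 0.00417 /min, Ea = 79.0 kJ/mol, ΔH = −11.0 kJ/mol)
    (constants at 5 °C)

In north-west at 0.500 h, isomer over target is 0.0572 against N of 0.0459. In east at 1.50 h it is 0.166 against 0.138. The neighbour is the north-west flask read at 2.0 h, where N grows with the time to 0.184 and gives a share of 84.5 %. That flask holds 56.0 % target and 16.1 % isomer, a share of 77.6 %.

All runs are simulated with made-up constants; scatter was added.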